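## Analysis of the target

CNP0525404.1 is a linearly fused tetracycle: a cyclopentenone (ring A), a cycloheptane (ring B), a dihydropyran (ring C) and a 5,6-dimethyl-α-pyrone (ring D). Ring B is numbered here B1 (hemiketal carbon, shared with ring C), B2 (CHOH), B3 (ketone), B4 (tertiary carbinol), B5 (enone β-carbon), B6 (CHMe) and B7 (ring-fusion CH); the other ring A carbons are A1 (=CH), A2 (C=O) and A3 (CMe2). All five stereocentres sit on ring B: B1 (S), B2 (R), B4 (R), B6 (R), B7 (R). With the face of the B6 methyl called β, the B2 hydroxyl and the B7 hydrogen are β, and the B1 hydroxyl, the B4 hydroxyl and the CH2 link from B7 to pyrone C-3 are α. Rings B and C are therefore trans-fused, with the hemiketal hydroxyl axial. The hemiketal is a vinylogous acylal (its ring oxygen is the pyrone C-4 oxygen), so it can open, and once B3 is a ketone the pyronyloxy group is a β-leaving group. The B3 ketone lies between two α-ketol carbinols, the B4 carbinol is an aldol of the ring A ketone, and the pyrone is electrophilic and absorbs light. The difficulty is four contiguous oxidised carbons B1–B4 on a seven-membered ring, two of them fully substituted and one next to the quaternary A3. The strategy rests on the fact that B1–B5 are five contiguous carbons with B1 bonded to the pyrone C-4 oxygen, while B6, B7 and the CH2 link form a but-2-enyl branch on pyrone C-3.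

## Retrosynthetic reasoning

**Hemiketal.** The B1–OH bond of 25 is traced back to the methyl ketal 24. A free hemiketal would open under every basic step of the route; the methyl ketal is base-stable and hydrolyses under mild acid. The forward step only has to exchange OMe for OH, and the configuration at B1 is then set by equilibration.

**B2 hydroxyl.** The B2–O bond of 24 is cut to give ketone 21. Only B2 can enolise, because B4 is fully substituted. The forward reaction must oxidise the B2 enol derivative on the β face, and it must avoid a free enolate long enough to expel the pyronyloxy group from B1.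

**B3 ketone.** Ketone 21 comes from diol 20 and that from silyl ether 19. The B3 oxygen is thus carried from the start as a stereocentre, which is used twice for stereocontrol before it is oxidised.

**Ring A.** In 19 the bonds B5=A1, A1–A2 and A3–B4 are cut. A3–B4 is an aldol bond between an isopropyl ketone and the B4 ketone (1,4-diketone 17 to aldol 18). A1–A2 is the bond between an acyl anion from 16 and the exo-methylene ketone 15, and the A1 carbon is a one-carbon Mannich unit added to ketone 12. This uses the B4 ketone and its α-methylene B5 exactly as the fragmentation delivers them. The forward sequence must close the five-membered ring on the β face of B4 and then introduce the B5=A1 double bond.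

**Ring B.** Ketone 12 is reconnected between B1 and B5 to give the cyclobutane 11. In 11 that bond is flanked by an oxygen donor on B1 and a ketone acceptor on B5, so strain-driven heterolysis opens the four- and five-membered rings into the seven-membered ring. The forward step has to break only this bond and trap B1 as the ketal.

**Key disconnection.** In 11 the bonds B1–B7 and B5–B6 are cut to give the pyronyloxy cyclopentenone 10. An enone–alkene [2+2] photocycloaddition forms both bonds, ring C and the cyclobutane in one operation. The tether through the pyrone fixes the regiochemistry and stays in the product as rings C and D.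

**Precursor.** The enol ether C–O bond of 10 is cut to give the crotyl pyrone 4 and the β-chloro enone 9; addition–elimination joins them. Pyrone 4 comes from 3 and carbonate 2 (from 1) by allylic alkylation at C-3. Chloro enone 9 comes from dione 8, which is reached from the enantiopure hydroxy enone 5 through silyl ether 6 and epoxy ketone 7. The stereocentre is therefore bought rather than made.

## Alternatives that were turned down

**Alternative 1: allenic Pauson–Khand reaction for rings A and B.** The disconnection removes the ring A carbonyl carbon and cuts the B4–B5 bond, leading to the allenyne A2. In the forward direction [Rh(CO)2Cl]2 mediates a carbonylative [2+2+1] cyclisation of the alkyne with the dimethyl-substituted allene double bond, giving the 4-alkylidene cyclopentenone A1. In its favour, rings A and B and the quaternary A3 are made in one catalytic step, and B6 and B7 can be set beforehand in an open chain. Against it, A1 carries a B3=B4 double bond inside a cross-conjugated dienone. Turning that into B4–OH and B3=O means oxidising an electron-poor alkene selectively next to a second enone double bond, with no nearby group to control the B4 face. The pyrone then has to be attached late through the hindered CH2 on B7 (C- versus O-alkylation of a 4-hydroxypyrone), and the B2 hydroxyl is still missing. On ring A this alternative is stronger, one step against four here. The chosen route offers instead rings B and C, the B1 oxygen and the B6/B7 pair in one step, with the pyrone in place from the beginning and the B3 oxygen already installed.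

**Alternative 2: vinylcarbenoid cyclopropanation–Cope (4+3) annulation for ring B.** The disconnection cuts the B6–B7 and B2–B3 bonds, leading to the vinyldiazoacetate A4 and the diene A5. Rh2(PTAD)4 of the handedness required for the drawn product generates the carbenoid from A4; it cyclopropanates the ethylidene bond of A5, and Cope rearrangement of the cis-divinylcyclopropane gives the cycloheptadiene A3. In its favour, the absolute configuration is set by a catalyst, the Cope step is stereospecific, and seven-membered ring formation of this type is well established. Against it, the carbenoid must choose the ethylidene bond over the more electron-rich silyl enol ether bond of A5, and both are hindered exocyclic alkenes. A3 has its double bond at B4=B5, so it must be transposed into B4–OH and a B5=A1 enone. Rings C and D must be built afterwards from the ester carbon, and B2 is still unoxidised. This alternative is stronger on absolute stereocontrol, where the chosen route relies on a purchased chiral enone. The chosen route offers a much shorter path from the key step to the target, because the pyrone, ring C and the B1 oxygen are already there.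

**Alternative 3: lactone carbonyl ylide cycloaddition for an oxygen-bridged ring B.** The disconnection cuts the B1–B2 and B3–B4 bonds and the bridging B4–O bond, leading to the diazoketone A7 and vinylene carbonate A8. Rh2(OAc)4 converts A7 into a carbenoid, the enol-lactone carbonyl oxygen captures it, and the six-membered ylide adds to A8 to give the cycloadduct A6. In its favour, A6 carries the oxygens at B1, B2, B3 and B4 and the complete ring B, and ring A would follow by a simple aldol condensation; on oxidation-state economy this is the strongest of the four plans. Against it, an enol-lactone carbonyl is a poor donor for ylide formation, the diazo carbon is flanked by the quaternary A3, and A8 is a sluggish dipolarophile, so carbenoid dimerisation and hydrogen shifts would compete. The face of the cycloaddition relative to B6/B7 is not obviously controlled. The resulting B2/B3 cis-diol would then have to be differentiated so that only B3 is oxidised. The chosen route introduces the oxygens one at a time, each already differentiated, and its key step belongs to a reaction class that tolerates crowding at the reacting carbons.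

Key step: step 8

Assumption: compounds 3 and 5 are taken as purchasable, and the B1/B2 arrangement of the natural product is taken to be the thermodynamically preferred one, because both centres can equilibrate through the open 2-hydroxy-1,3-diketone form.

## Route

Step 1
Reactants: 1 (E)-but-2-en-1-ol
Product: 2 (E)-but-2-en-1-yl methyl carbonate
Conditions: ClCO2Me, pyridine, CH2Cl2, 0 °C
Reagents that add atoms: methyl chloroformate, COC(Cl)=O
Why: Acylation of a primary allylic alcohol gives the carbonate; it serves as a neutral precursor of the π-crotyl palladium complex and releases its own base on ionisation.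

Step 2
Reactants: 3 4-hydroxy-5,6-dimethyl-2H-pyran-2-one; 2 (E)-but-2-en-1-yl methyl carbonate
Product: 4 3-[(E)-but-2-en-1-yl]-4-hydroxy-5,6-dimethyl-2H-pyran-2-one
Conditions: Pd(PPh3)4 (5 mol %), THF, 40 °C, slight excess of 3
Reagents that add atoms: none
Why: Tsuji–Trost allylation: zerovalent palladium ionises the carbonate, the released methoxide deprotonates the acidic pyrone, and C-3 attacks the less hindered terminus of the syn π-crotyl complex to give the linear E product. Any O-crotyl ether is itself an allylic electrophile and is returned to the complex, so the C-alkylated pyrone should accumulate.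

Step 3
Reactants: 5 (R)-4-hydroxycyclopent-2-en-1-one
Product: 6 (R)-4-(triisopropylsilyloxy)cyclopent-2-en-1-one
Conditions: i-Pr3SiCl, imidazole, DMF, 0 °C to rt
Reagents that add atoms: triisopropylsilyl chloride, CC(C)[Si](Cl)(C(C)C)C(C)C
Why: Standard silylation of a secondary alcohol under mild base, which the elimination-prone hydroxy enone tolerates. The triisopropylsilyl group is chosen because it resists acid, fluoride-free base and 1,2-migration in the later steps.

Step 4
Reactants: 6 (R)-4-(triisopropylsilyloxy)cyclopent-2-en-1-one
Product: 7 (4R)-2,3-epoxy-4-(triisopropylsilyloxy)cyclopentan-1-one (oxirane trans to the silyloxy group)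
Conditions: 30% aq. H2O2, NaOH (cat.), MeOH, −20 °C
Reagents that add atoms: hydrogen peroxide, OO
Why: Weitz–Scheffer nucleophilic epoxidation of the enone; hydroperoxide adds to the β-carbon anti to the bulky silyloxy group. The two new centres are removed in the next step, so only the conversion matters.

Step 5
Reactants: 7 (4R)-2,3-epoxy-4-(triisopropylsilyloxy)cyclopentan-1-one
Product: 8 (R)-4-(triisopropylsilyloxy)cyclopentane-1,3-dione
Conditions: Pd(PPh3)4 (5 mol %), 1,2-bis(diphenylphosphino)ethane (5 mol %), toluene, 80 °C
Reagents that add atoms: none
Why: Isomerisation of an α,β-epoxy ketone to a 1,3-diketone catalysed by zerovalent palladium: insertion into the Cα–O bond, then β-hydride elimination from the carbinol carbon and tautomerisation. The silyloxy-bearing carbon is not involved, so its configuration is retained.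

Step 6
Reactants: 8 (R)-4-(triisopropylsilyloxy)cyclopentane-1,3-dione
Product: 9 (R)-3-chloro-5-(triisopropylsilyloxy)cyclopent-2-en-1-one
Conditions: (COCl)2, DMF (cat.), CH2Cl2, 0 °C to rt
Reagents that add atoms: oxalyl chloride, O=C(Cl)C(Cl)=O
Why: Vinylogous acid chloride formation: the enol oxygen is activated and chloride replaces it by addition–elimination. The oxygen and carbon remote from the bulky, electron-withdrawing silyloxy group are the more accessible and more nucleophilic pair, so chloride should end up on the carbon next to CH2 and the carbonyl next to the stereocentre.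

Step 7
Reactants: 4 3-[(E)-but-2-en-1-yl]-4-hydroxy-5,6-dimethyl-2H-pyran-2-one; 9 (R)-3-chloro-5-(triisopropylsilyloxy)cyclopent-2-en-1-one
Product: 10 3-[(E)-but-2-en-1-yl]-5,6-dimethyl-4-{[(4R)-3-oxo-4-(triisopropylsilyloxy)cyclopent-1-en-1-yl]oxy}-2H-pyran-2-one
Conditions: i-Pr2NEt, DABCO (10 mol %), MeCN, 0 °C to rt
Reagents that add atoms: none
Why: Addition–elimination of the pyrone 4-oxygen on the β-chloro enone, with DABCO forming a more reactive β-ammonium enone. C-3 of the pyrone is blocked by the crotyl group, so O-attack is the only productive path, and the amine bases are too weak to epimerise the α-silyloxy ketone.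

Step 8
Reactants: 10 3-[(E)-but-2-en-1-yl]-5,6-dimethyl-4-{[(4R)-3-oxo-4-(triisopropylsilyloxy)cyclopent-1-en-1-yl]oxy}-2H-pyran-2-one
Product: 11 cyclobutane photoadduct: rings C and D, a cyclobutane (B1, B5, B6, B7) and a 2-silyloxycyclopentanone (B1–B5); cyclobutane cis-fused to ring C and to the cyclopentanone, B6 methyl trans to the CH2 link on B7, silyloxy group on the cyclopentanone face opposite the cyclobutane
Conditions: hν (366 nm), degassed CH2Cl2 (2 mM), −40 °C
Reagents that add atoms: none
Why: Long-wavelength excitation of the β-alkoxy enone and intersystem crossing give the twisted triplet enone; the closest known reaction type is the intramolecular [2+2] photocycloaddition of β-alkoxy enones used in de Mayo sequences. Ring C closes first by 6-exo attack of the oxygen-bearing β-carbon (B1) on the inner alkene carbon (B7), which the rigid cis C-3=C-4 bond of the pyrone holds in reach; this gives the straight and not the crossed adduct. The resulting triplet 1,4-biradical (α-keto radical at B5, secondary radical at B6) then closes the cyclobutane by radical combination after spin inversion. B1 and B5 must be cis because a cyclobutane can only be cis-fused to a five-membered ring, and B7 follows from the tether, which can only reach the face from which the ring C oxygen departs. The absolute sense is set by the silyloxy group, which projects over one face of the nearly flat cyclopentenone and sends the alkene to the other. B6 keeps the E geometry if closure is faster than rotation about the B6–B7 bond; the rotamer with the methyl turned away from the CH2 link leads to the same isomer. Chemoselectivity relies on irradiating above the pyrone absorption; the crotyl group can reach the pyrone 5,6-bond only through a strained bridged ring, and dilution suppresses pyrone dimerisation.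

Step 9
Reactants: 11 cyclobutane photoadduct
Product: 12 ring B ketone as B1 methyl ketal (tricycle B–C–D: B1 OMe α and ring C oxygen β, B3 silyloxy α, B4 ketone, B5 CH2, B6 methyl β, B7 H β)
Conditions: camphorsulfonic acid (20 mol %), MeOH (10 equiv), CH2Cl2, 0 °C to rt
Reagents that add atoms: methanol, CO
Why: De Mayo-type fragmentation of a donor–acceptor cyclobutane: protonation of the B4 ketone and push from the ring C oxygen break the strained B1–B5 bond, giving the B4 enol and a B1 oxocarbenium ion. Methanol adds axially, so the ketal should form trans-fused with OMe anti to the B7 hydrogen, the anomerically favoured arrangement. Methanol is used instead of water so that the product cannot open to a hydroxypyrone and a ketone in the basic steps that follow.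

Step 10
Reactants: 12 ring B ketone methyl ketal
Product: 15 B5-methylene ketone (exo-methylene on B5 conjugated to the B4 ketone), via Mannich base 13 (not isolated), via trimethylammonium iodide 14 (not isolated)
Conditions: LiN(SiMe3)2, THF, −78 °C; [Me2N=CH2]I, −78 to 0 °C; then MeI, THF, rt; then aq. NaHCO3, CH2Cl2, rt
Reagents that add atoms: N,N-dimethylmethyleneiminium iodide, C=[N+](C)C.[I-]
Why: Kinetic deprotonation takes the unhindered B5 methylene and not the B3 methine that carries the silyloxy group; the enolate is aminomethylated (Mannich reaction), and quaternisation followed by mild base gives the α-methylene ketone by elimination. The methyl ketal and the pyrone methyl groups are not deprotonated by the silylamide at −78 °C.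

Step 11
Reactants: 15 B5-methylene ketone; 16 2-methylpropanal
Product: 17 1,4-diketone: B5 carries CH2–C(=O)–CH(CH3)2 (mixture of B5 epimers)
Conditions: 3-benzyl-5-(2-hydroxyethyl)-4-methylthiazolium chloride (20 mol %), Et3N (50 mol %), 1,4-dioxane, 70 °C
Reagents that add atoms: none
Why: Stetter reaction: the thiazolylidene converts the aldehyde into an acyl anion equivalent that adds to the unhindered methylene terminus of the enone. The B5 centre formed on protonation is removed later, and an aprotic solvent keeps the ketal from exchanging.

Step 12
Reactants: 17 1,4-diketone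
Product: 18 ring A aldol: 3-hydroxy-2,2-dimethylcyclopentanone fused at B4–B5 (B4 OH α, A3 on the β face, B5 H α)
Conditions: t-BuOK (30 mol %), t-BuOH/THF, −20 to 0 °C
Reagents that add atoms: none
Why: Intramolecular aldol addition: among the equilibrating enolates only the one at the isopropyl carbon (A3) can close a five-membered ring onto the B4 ketone, and the product cannot dehydrate because A3 becomes quaternary. Attack anti to the α-silyloxy group on B3 (Felkin–Anh) should place A3 on the β face and the new hydroxyl on the α face; B5 epimerises under the conditions, so both epimers of 17 can feed this pathway.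

Step 13
Reactants: 18 ring A aldol
Product: 19 ring A enone (B5=A1 double bond conjugated to the A2 ketone; B4 OH α)
Conditions: IBX, 4-methoxypyridine N-oxide, DMSO, rt to 40 °C
Reagents that add atoms: none
Why: IBX dehydrogenation of a ketone to an enone; A1 is the only enolisable position of the A2 ketone, so the double bond can form only towards B5. The conditions are not basic, so the β-hydroxy ketone is not exposed to retro-aldol cleavage.

Step 14
Reactants: 19 ring A enone
Product: 20 B3,B4-diol (B3 OH α, B4 OH α)
Conditions: HF·pyridine, pyridine, THF, 0 °C to rt
Reagents that add atoms: none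
Why: Fluoride cleavage of the silyl ether under buffered, weakly acidic conditions that spare the methyl ketal, the enone and the aldol unit.

Step 15
Reactants: 20 B3,B4-diol
Product: 21 B3 ketone (B4 OH α, B2 CH2, B1 methyl ketal)
Conditions: Dess–Martin periodinane, pyridine, CH2Cl2, 0 °C to rt
Reagents that add atoms: none
Why: Periodinane oxidation of the only secondary alcohol; the tertiary B4 hydroxyl cannot be oxidised, and the buffered, neutral medium avoids β-elimination from the new β-ketal ketone.

Step 16
Reactants: 21 B3 ketone
Product: 24 B2-hydroxy B3-ketone as B1 methyl ketal (B2 OH β, B1 OMe α, B4 OH α), via bis(trimethylsilyl) enol ether 22 (not isolated), via silyloxy epoxide 23 (not isolated)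
Conditions: NaN(SiMe3)2 added to 21 and Me3SiCl (in situ quench), THF, −78 °C; then dimethyldioxirane, acetone/CH2Cl2, −40 °C; then Et3N·3HF, THF, 0 °C
Reagents that add atoms: dimethyldioxirane, CC1(C)OO1
Why: Rubottom oxidation: the enolate can form only towards B2 and is silylated as it forms, so it has little time to expel the pyronyloxy group from B1; the B4 hydroxyl is silylated at the same time. The α face of the enol ether is covered by the axial B1 methoxy group and the B4 silyloxy group, while the β face carries only ring-bound atoms, so the dioxirane should deliver oxygen to the β face of B2. Fluoride then opens the silyloxy epoxide and removes both silyl groups.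

Step 17
Reactants: 24 B2-hydroxy B3-ketone methyl ketal
Product: 25 CNP0525404.1
Conditions: 1 M aq. HCl, THF, rt
Reagents that add atoms: water, O
Why: Acid hydrolysis of the mixed methyl/pyronyl ketal, a vinylogous acylal that ionises readily; water replaces methanol and the hemiketal re-closes in its preferred trans-fused form with the axial hydroxyl. B2 and B7 can equilibrate through the open form only towards the same arrangement.

## Compound list

1 | (E)-but-2-en-1-ol | C/C=C/CO | starting material
2 | (E)-but-2-en-1-yl methyl carbonate | C/C=C/COC(=O)OC | intermediate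
3 | 4-hydroxy-5,6-dimethyl-2H-pyran-2-one | Cc1oc(=O)cc(O)c1C | starting material
4 | 3-[(E)-but-2-en-1-yl]-4-hydroxy-5,6-dimethyl-2H-pyran-2-one | C/C=C/Cc1c(O)c(C)c(C)oc1=O | intermediate
5 | (R)-4-hydroxycyclopent-2-en-1-one | O=C1C=C[C@H](O)C1 | starting material
6 | (R)-4-(triisopropylsilyloxy)cyclopent-2-en-1-one | O=C1C=C[C@H](O[Si](C(C)C)(C(C)C)C(C)C)C1 | intermediate
7 | (4R)-2,3-epoxy-4-(triisopropylsilyloxy)cyclopentan-1-one, oxirane trans to the silyloxy group | O=C1[C@H]2O[C@H]2[C@H](O[Si](C(C)C)(C(C)C)C(C)C)C1 | intermediate
8 | (R)-4-(triisopropylsilyloxy)cyclopentane-1,3-dione | O=C1CC(=O)C[C@H]1O[Si](C(C)C)(C(C)C)C(C)C | intermediate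
9 | (R)-3-chloro-5-(triisopropylsilyloxy)cyclopent-2-en-1-one | O=C1C=C(Cl)C[C@H]1O[Si](C(C)C)(C(C)C)C(C)C | intermediate
10 | 3-[(E)-but-2-en-1-yl]-5,6-dimethyl-4-{[(4R)-3-oxo-4-(triisopropylsilyloxy)cyclopent-1-en-1-yl]oxy}-2H-pyran-2-one | C/C=C/Cc1c(OC2=CC(=O)[C@H](O[Si](C(C)C)(C(C)C)C(C)C)C2)c(C)c(C)oc1=O | intermediate
11 | cyclobutane photoadduct (rings C and D, cyclobutane B1/B5/B6/B7, 2-silyloxycyclopentanone) | Cc1oc(=O)c2c(c1C)O[C@@]13C[C@@H](O[Si](C(C)C)(C(C)C)C(C)C)C(=O)[C@@H]1[C@H](C)[C@H]3C2 | intermediate
12 | ring B ketone as B1 methyl ketal (B3 silyloxy α, B6 methyl β) | Cc1oc(=O)c2c(c1C)O[C@]1(OC)C[C@@H](O[Si](C(C)C)(C(C)C)C(C)C)C(=O)C[C@H](C)[C@H]1C2 | intermediate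
13 | Mannich base: B5-(dimethylaminomethyl) derivative of 12 (B5 epimers) | Cc1oc(=O)c2c(c1C)O[C@]1(OC)C[C@@H](O[Si](C(C)C)(C(C)C)C(C)C)C(=O)C(CN(C)C)[C@H](C)[C@H]1C2 | intermediate
14 | trimethylammonium iodide of 13 (B5 epimers) | Cc1oc(=O)c2c(c1C)O[C@]1(OC)C[C@@H](O[Si](C(C)C)(C(C)C)C(C)C)C(=O)C(C[N+](C)(C)C)[C@H](C)[C@H]1C2.[I-] | intermediate
15 | B5-methylene ketone | Cc1oc(=O)c2c(c1C)O[C@]1(OC)C[C@@H](O[Si](C(C)C)(C(C)C)C(C)C)C(=O)C(=C)[C@H](C)[C@H]1C2 | intermediate
16 | 2-methylpropanal | CC(C)C=O | starting material
17 | 1,4-diketone: B5-(3-methyl-2-oxobutyl) derivative of 12 (B5 epimers) | Cc1oc(=O)c2c(c1C)O[C@]1(OC)C[C@@H](O[Si](C(C)C)(C(C)C)C(C)C)C(=O)C(CC(=O)C(C)C)[C@H](C)[C@H]1C2 | intermediate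
18 | ring A aldol (B4 OH α, B5 H α, saturated ring A ketone) | Cc1oc(=O)c2c(c1C)O[C@]1(OC)C[C@@H](O[Si](C(C)C)(C(C)C)C(C)C)[C@@]3(O)[C@H](CC(=O)C3(C)C)[C@H](C)[C@H]1C2 | intermediate
19 | ring A enone with B3 silyl ether and B1 methyl ketal | Cc1oc(=O)c2c(c1C)O[C@]1(OC)C[C@@H](O[Si](C(C)C)(C(C)C)C(C)C)[C@@]3(O)C(=CC(=O)C3(C)C)[C@H](C)[C@H]1C2 | intermediate
20 | B3,B4-diol | Cc1oc(=O)c2c(c1C)O[C@]1(OC)C[C@@H](O)[C@@]3(O)C(=CC(=O)C3(C)C)[C@H](C)[C@H]1C2 | intermediate
21 | B3 ketone with B1 methyl ketal (B2-deoxy, O-methyl target) | Cc1oc(=O)c2c(c1C)O[C@]1(OC)CC(=O)[C@@]3(O)C(=CC(=O)C3(C)C)[C@H](C)[C@H]1C2 | intermediate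
22 | bis(trimethylsilyl) derivative of 21: B2=B3 silyl enol ether and B4 silyl ether | Cc1oc(=O)c2c(c1C)O[C@]1(OC)C=C(O[Si](C)(C)C)[C@@]3(O[Si](C)(C)C)C(=CC(=O)C3(C)C)[C@H](C)[C@H]1C2 | intermediate
23 | silyloxy epoxide of 22 (oxirane on the β face of B2–B3) | Cc1oc(=O)c2c(c1C)O[C@]1(OC)[C@@H]4O[C@]4(O[Si](C)(C)C)[C@@]3(O[Si](C)(C)C)C(=CC(=O)C3(C)C)[C@H](C)[C@H]1C2 | intermediate
24 | O-methyl target: B2 OH β, B3 ketone, B1 methyl ketal | Cc1oc(=O)c2c(c1C)O[C@]1(OC)[C@H](O)C(=O)[C@@]3(O)C(=CC(=O)C3(C)C)[C@H](C)[C@H]1C2 | intermediate
25 | CNP0525404.1 | Cc1oc(=O)c2c(c1C)O[C@]1(O)[C@H](O)C(=O)[C@@]3(O)C(=CC(=O)C3(C)C)[C@H](C)[C@H]1C2 | target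

## Step count and risk

Total: 17 steps. Longest linear sequence: 15 steps (5 to 25, steps 3–17); the pyrone branch (steps 1 and 2) joins at step 7.

**Step 8 (key step).** The most likely failure is loss of the crotyl geometry: the triplet 1,4-biradical can rotate about the B6–B7 bond before it closes, which would give the B6 epimer. Behind that stand leakage of the triplet energy to the pyrone and incomplete facial control by a silyloxy group that is 1,3 to both reacting carbons. The fallback sets B6 by conjugate addition instead of alkene geometry; it sets out from 3 and 9 and returns at 12. Pd(PPh3)4-catalysed allylation of 3 with allyl methyl carbonate gives 3-allyl-4-hydroxy-5,6-dimethylpyran-2-one F1. Coupling with 9 as in step 7 gives the allyl analogue of the precursor F2, and irradiation as in step 8 gives the des-methyl photoadduct F3, which has no alkene geometry to lose. Methanolysis as in step 9 gives the des-methyl ketone F4. LiN(SiMe3)2 and PhSeBr give the B5 phenylselenide F5, and H2O2 gives the B5=B6 cycloheptenone F6 by selenoxide elimination. Me2CuLi with Me3SiCl then adds methyl to B6 anti to the CH2 link on B7, which after aqueous work-up is 12.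

**Step 9.** The pyronyloxy oxygen is a weak donor because its lone pair is shared with the pyrone, so heterolysis of the B1–B5 bond under protic acid may be slow; forcing it risks exchange at the ketal or loss of the silyl ether. The fallback is a silyl-triflate-mediated opening; it sets out from 11 and returns at 13. Me3SiOTf (catalytic) with MeOSiMe3 in CH2Cl2 at −78 °C silylates the B4 ketone, the B1–B5 bond breaks, and the oxocarbenium ion is trapped to give the B4 trimethylsilyl enol ether of the methyl ketal F7. This enol ether is regiodefined, so it reacts directly with [Me2N=CH2]I to give 13, and the route continues with MeI and NaHCO3 as in step 10.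

**Step 12.** The aldol joins two fully substituted carbons, so the equilibrium may lie towards the open diketone. The base can also epimerise B3 and so remove the element that controls the B4 face, or close the bridged ring from B3 onto the side-chain ketone instead. The fallback replaces the reversible aldol by an irreversible addition and a metathesis; it sets out from 15 and returns at 19. The lithium enolate of N-methoxy-N-methylisobutyramide (LDA, then CeCl3, THF, −78 °C) adds 1,2 to the B4 ketone anti to the silyloxy group and gives the β-hydroxy Weinreb amide F8. Vinylmagnesium bromide converts it into the vinyl ketone F9, and ring-closing metathesis of the vinyl ketone with the B5 methylene (second-generation Grubbs catalyst, toluene, 80 °C) gives 19, without the dehydrogenation of step 13.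

**Step 16.** The enolate or the silyl enol ether next to the B1 ketal can expel the pyronyloxy group and open ring C to a β-methoxy enone; facial selectivity on a flexible seven-membered ring is the second uncertainty. The fallback makes this elimination the first step; it sets out from 21 and returns at 25. DBU and acetic anhydride open ring C and cap the released pyrone oxygen, giving the ring-opened β-methoxy enone with a 4-acetoxypyrone F10. Dimethyldioxirane epoxidises the electron-rich B1=B2 enol ether bond to the methoxy epoxide F11, as in the oxidation of a flavone to a flavonol. Aqueous HCl in THF then opens the epoxide, hydrolyses the acetate and the methyl enol ether, and lets the 2-hydroxy-1,3-diketone close to 25 under thermodynamic control.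

**Step 2.** Attack at the substituted terminus of the π-crotyl complex would give the branched isomer, and a second allylation at C-3 is possible. The fallback replaces the allylic alkylation by a sigmatropic route; it sets out from 3 and returns at 4. Mitsunobu etherification of 3 with but-3-en-2-ol (PPh3, DIAD, THF) gives 4-(but-3-en-2-yloxy)-5,6-dimethylpyran-2-one F12. Claisen rearrangement in toluene at reflux then moves the allyl unit to C-3 with transposition, through a chair transition state with the methyl equatorial, and gives the linear E-crotyl pyrone 4.

## Further compounds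

F1 | step 8 | 3-allyl-4-hydroxy-5,6-dimethyl-2H-pyran-2-one | C=CCc1c(O)c(C)c(C)oc1=O
F2 | step 8 | 3-allyl-5,6-dimethyl-4-{[(4R)-3-oxo-4-(triisopropylsilyloxy)cyclopent-1-en-1-yl]oxy}-2H-pyran-2-one | C=CCc1c(OC2=CC(=O)[C@H](O[Si](C(C)C)(C(C)C)C(C)C)C2)c(C)c(C)oc1=O
F3 | step 8 | des-methyl cyclobutane photoadduct (B6 CH2) | Cc1oc(=O)c2c(c1C)O[C@@]13C[C@@H](O[Si](C(C)C)(C(C)C)C(C)C)C(=O)[C@@H]1C[C@H]3C2
F4 | step 8 | des-methyl ring B ketone as B1 methyl ketal | Cc1oc(=O)c2c(c1C)O[C@]1(OC)C[C@@H](O[Si](C(C)C)(C(C)C)C(C)C)C(=O)CC[C@H]1C2
F5 | step 8 | B5-phenylselenyl derivative of F4 (B5 epimers) | Cc1oc(=O)c2c(c1C)O[C@]1(OC)C[C@@H](O[Si](C(C)C)(C(C)C)C(C)C)C(=O)C([Se]c3ccccc3)C[C@H]1C2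
F6 | step 8 | B5=B6 cycloheptenone as B1 methyl ketal | Cc1oc(=O)c2c(c1C)O[C@]1(OC)C[C@@H](O[Si](C(C)C)(C(C)C)C(C)C)C(=O)C=C[C@H]1C2
F7 | step 9 | B4 trimethylsilyl enol ether (B4=B5) of the B1 methyl ketal | Cc1oc(=O)c2c(c1C)O[C@]1(OC)C[C@@H](O[Si](C(C)C)(C(C)C)C(C)C)C(O[Si](C)(C)C)=C[C@H](C)[C@H]1C2
F8 | step 12 | β-hydroxy Weinreb amide: B4 OH α, B4 bearing CMe2C(=O)N(OMe)Me, B5 methylene | Cc1oc(=O)c2c(c1C)O[C@]1(OC)C[C@@H](O[Si](C(C)C)(C(C)C)C(C)C)[C@](O)(C(C)(C)C(=O)N(C)OC)C(=C)[C@H](C)[C@H]1C2
F9 | step 12 | vinyl ketone: B4 OH α, B4 bearing CMe2C(=O)CH=CH2, B5 methylene | Cc1oc(=O)c2c(c1C)O[C@]1(OC)C[C@@H](O[Si](C(C)C)(C(C)C)C(C)C)[C@](O)(C(C)(C)C(=O)C=C)C(=C)[C@H](C)[C@H]1C2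
F10 | step 16 | ring-C-opened β-methoxy enone (B1=B2) with 4-acetoxypyrone | CC(=O)Oc1c(C)c(C)oc(=O)c1C[C@H]1C(OC)=CC(=O)[C@@]2(O)C(=CC(=O)C2(C)C)[C@@H]1C
F11 | step 16 | B1,B2-epoxide of F10 (methoxy oxirane, epoxide configuration not defined) | CC(=O)Oc1c(C)c(C)oc(=O)c1C[C@H]1C2(OC)OC2C(=O)[C@@]3(O)C(=CC(=O)C3(C)C)[C@@H]1C
F12 | step 2 | 4-(but-3-en-2-yloxy)-5,6-dimethyl-2H-pyran-2-one (racemic) | C=CC(C)Oc1cc(=O)oc(C)c1C
A1 | alternative 1 | ring A–B 4-alkylidenecyclopentenone with B1 dioxolane and PMB-protected CH2OH on B7 | O=C1C=C2C(=CCC3(OCCO3)[C@H](COCc3ccc(OC)cc3)[C@H]2C)C1(C)C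
A2 | alternative 1 | allenyne precursor: terminal alkyne on the CHMe carbon, dioxolane, 1,1-dimethylallene | C#C[C@H](C)[C@@H](COCc1ccc(OC)cc1)C1(OCCO1)CC=C=C(C)C
A3 | alternative 2 | ring B cycloheptadiene (β-keto ester silyl enol ether) fused to ketal-protected ring A | COC(=O)C1=C(O[Si](C)(C)C(C)(C)C)C[C@H](O[Si](C)(C)C(C)(C)C)C2=C(CC3(OCCO3)C2(C)C)[C@@H]1C
A4 | alternative 2 | methyl 3-(tert-butyldimethylsilyloxy)-2-diazobut-3-enoate | COC(=O)C(=[N+]=[N-])C(=C)O[Si](C)(C)C(C)(C)C
A5 | alternative 2 | bis-exocyclic diene: ethylidene and silyloxymethylene on the ring A ketal | CC(C)(C)[Si](C)(C)O/C=C1/C(=C/C)CC2(OCCO2)C1(C)C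
A6 | alternative 3 | oxygen-bridged ring B cycloadduct (bridging ketal, cyclic carbonate) | Cc1oc(=O)c2c(c1C)O[C@@]13O[C@@](C(C)(C)C4(C)OCCO4)(C(=O)[C@H](C)[C@H]1C2)[C@H]1OC(=O)O[C@@H]31
A7 | alternative 3 | diazoketone on the ring C enol lactone | Cc1oc(=O)c2c(c1C)OC(=O)[C@H](C2)[C@@H](C)C(=O)C(=[N+]=[N-])C(C)(C)C1(C)OCCO1
A8 | alternative 3 | vinylene carbonate | O=C1OC=CO1
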